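The constants give the flask two clocks. The starting material turns to target at 0.021 s⁻¹, while target passes to the isomer of the product at 0.046 s⁻¹ and returns at 0.0287 s⁻¹, with the equilibrium constant 1.6 read as forward over back.

    starting material → target (k1 = 0.021 s⁻¹)
    target ⇌ isomer of the product (K2 = 1.6, k2 = 0.046 s⁻¹)

common to all: starting material 0.0050 M
- south-east: time 20 s; a closed flask charged with all of it at once and left for 20 s
- east: one stirred flow tank at steady state, fed with the mixture as stated, mean residence time 100 s
- north: one stirred flow tank at steady state, fed with the mixture as stated, mean residence time 20 s

* order of the set-ups by the share of target in all that became target or isomer of the product, at the outlet or at the end, highest first (south-east / east / north)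
* share of target in all that became target or isomer of the product, at the outlet or at the end, south-east
* share of target in all that became target or isomer of the product, at the outlet or at the end, east
* share of target in all that became target or isomer of the product, at the outlet or at the end, north

The share asked for is c(target) over the sum of c(target) and c(isomer of the product). The two species exchange as one mode, with a relaxation time of the pair, the inverse of the sum of forward and back constants, of 13.4 s. The share can be solved at both ends. A newborn portion is pure target, the end of kinetic control, while a portion much older than this time holds the equilibrium share 38.5%, the end of thermodynamic control. Between the ends, a portion of age a keeps exp(−a/θ) of its excess over equilibrium, θ being the relaxation time.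

A stirred tank at steady state forms target at a constant rate and holds an exponential spread of ages with mean τ, the residence time, so the excess kept is one over one plus τ/θ. East, at 100 s, then gives 45.7%, and north, at 20.0 s, gives 63.1%.

In the closed south-east flask, target born evenly over 20 s would keep 51.9% of its excess, so this first estimate of the share is 70.4%. The estimate for south-east is thus higher than that for north, and the one for north is higher than that for east.

The weak link is the even birth: by the end of the run in south-east, the birth rate has sunk to 65.7% of its start. Weighting births by that decay favours older portions, and the excess kept is lower than under even birth, at 49.3%. The reckoned share in south-east becomes 68.8%.

The forecast gave 68.8% for south-east, 45.7% for east and 63.1% for north, ranked south-east > north > east, reasoning that “the reverse constant is 0.046/1.6”.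

The flask gives 68.8% for south-east, 45.7% for east and 63.1% for north, ranked south-east > north > east, so the forecast held. With the exchange struck out, east stands at 100%, the pure end. Left for 200 s, the south-east flask has run 14.9 relaxation times, and the same weighted excess, 0.595%, puts its share at 38.8%, and the flask stands at 38.8%.

Its constants are assumed; no experiment stands behind them.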